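**Strategy.** The route rests on breaking the lactone C–O bond of the 12-membered ring while the acyl carbon is stored as a ketene precursor. With the arene numbered C1 (bears the lactone C=O), C2 (OMe), C3, C4 (O), C5 and C6 (bears the macrocyclic CH2), the carbonyl carbon and the benzylic carbon sit on the adjacent atoms C1 and C6, so they can be joined in a benzocyclobutenone. Light opens that four-membered ring to an ortho-quinoid ketene, the chain hydroxyl adds to it, and a hydrogen shift restores the arene: one operation gives the macrolactone. The precursor is a 5-methoxy-3-silyloxybenzocyclobutenone whose sp3 carbon carries the (7R)-7-hydroxyoctyl chain.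

Key step: step 10

Assumption: (S)-4-methyldihydrofuran-2(3H)-one 20 is taken as a purchasable building block; in bicyclo[4.2.0]octatrienone numbering the ketone C7 is bonded to bridgehead C6, so the methoxy group beside it is at C5 and the protected oxygen at C3, and that oxygen is carried as a triisopropylsilyl ether because it can be placed selectively and survives the acidic fluoride step.

**Route**

Step 1
Reactants: 1 5-iodovanillin (4-hydroxy-3-iodo-5-methoxybenzaldehyde)
Product: 2 2-iodo-6-methoxybenzene-1,4-diol
Conditions: H2O2 (30% aq.), NaOH, THF/H2O, 0 °C to rt, Ar; then 1 M HCl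
Reagents that add atoms: hydrogen peroxide, OO
Why: Dakin oxidation, in which the para-hydroxy aldehyde adds hydroperoxide, the electron-rich aryl group migrates to oxygen and the aryl formate is hydrolysed in situ, so the formyl carbon is exchanged for the future C4 oxygen while iodine and methoxy stay on either side of the other hydroxyl.

Step 2
Reactants: 2 2-iodo-6-methoxybenzene-1,4-diol
Product: 3 2-iodo-6-methoxy-4-[(triisopropylsilyl)oxy]phenol
Conditions: TIPSCl (1.05 equiv), imidazole, CH2Cl2, 0 °C
Reagents that add atoms: triisopropylsilyl chloride, CC(C)[Si](Cl)(C(C)C)C(C)C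
Why: Sterically controlled silylation, in which the bulky silyl chloride should react only at the hydroxyl flanked by two hydrogens and leave the one wedged between iodine and methoxy free.

Step 3
Reactants: 3 2-iodo-6-methoxy-4-[(triisopropylsilyl)oxy]phenol
Product: 4 2-iodo-6-methoxy-4-[(triisopropylsilyl)oxy]phenyl trifluoromethanesulfonate
Conditions: Tf2O, pyridine, CH2Cl2, 0 °C
Reagents that add atoms: trifluoromethanesulfonic anhydride, FC(F)(F)S(=O)(=O)OS(=O)(=O)C(F)(F)F
Why: O-sulfonylation of the remaining phenol gives an ortho-iodoaryl triflate, the standard low-temperature aryne precursor, with the leaving group on the carbon next to OMe.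

Step 4
Reactants: 5 8-bromooct-1-ene; 6 (R)-propylene oxide
Product: 8 (R)-undec-10-en-2-ol, via oct-7-enylmagnesium bromide 7 (not isolated)
Conditions: Mg, THF, 40 °C; then CuBr·SMe2 (10 mol %), 6, −30 to 0 °C; then 1 M HCl
Reagents that add atoms: none
Why: Copper-catalysed Grignard opening of the epoxide at its unsubstituted carbon (SN2), which does not touch the stereocenter, so the R configuration of 6 is carried into the carbinol.

Step 5
Reactants: 8 (R)-undec-10-en-2-ol
Product: 9 (R)-tert-butyldimethyl(undec-10-en-2-yloxy)silane
Conditions: TBSCl, imidazole, DMF, rt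
Reagents that add atoms: tert-butyldimethylsilyl chloride, CC(C)(C)[Si](C)(C)Cl
Why: Standard silyl protection of the secondary alcohol so that no O–H is present during enolate and aryllithium chemistry.

Step 6
Reactants: 9 (R)-tert-butyldimethyl(undec-10-en-2-yloxy)silane
Product: 10 methyl (9R)-9-[(tert-butyldimethylsilyl)oxy]decanoate
Conditions: O3, NaOH (2.5 M in MeOH), CH2Cl2, −78 °C
Reagents that add atoms: ozone, [O-][O+]=O; methanol, CO
Why: Ozonolysis in methanolic NaOH converts the terminal alkene directly into the methyl ester with loss of the terminal carbon, and the silyl ether and the remote stereocenter are inert at −78 °C.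

Step 7
Reactants: 10 methyl (9R)-9-[(tert-butyldimethylsilyl)oxy]decanoate
Product: 11 (9R)-1,9-bis[(tert-butyldimethylsilyl)oxy]-1-methoxydec-1-ene (E/Z mixture, used crude)
Conditions: LDA, THF, −78 °C; TBSCl, DMPU, −78 °C to rt; pentane, filtration
Reagents that add atoms: tert-butyldimethylsilyl chloride, CC(C)(C)[Si](C)(C)Cl
Why: O-silylation of the ester enolate gives the ketene silyl acetal, whose double-bond geometry is irrelevant because the configuration of both carbons is erased later.

Step 8
Reactants: 4 2-iodo-6-methoxy-4-[(triisopropylsilyl)oxy]phenyl trifluoromethanesulfonate; 11 (9R)-1,9-bis[(tert-butyldimethylsilyl)oxy]-1-methoxydec-1-ene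
Product: 13 benzocyclobutenone methyl silyl acetal (stereoisomer mixture), via 3-methoxy-5-(triisopropylsilyloxy)benzyne 12 (not isolated)
Conditions: 11 (1.5 equiv), n-BuLi (1.1 equiv), THF, −78 °C; excess 11 returns as ester 10 on work-up
Reagents that add atoms: none
Why: Iodine–lithium exchange and loss of LiOTf give aryne 12, which undergoes stepwise (2+2) cycloaddition with the ketene silyl acetal; the nucleophilic chain-bearing carbon attacks the aryne carbon remote from OMe (the aryl anion develops next to the inductively stabilizing OMe), so the acetal carbon ends on C1 beside OMe and the chain-bearing carbon on C6.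

Step 9
Reactants: 13 benzocyclobutenone methyl silyl acetal
Product: 14 8-[(7R)-7-hydroxyoctyl]-5-methoxy-3-[(triisopropylsilyl)oxy]bicyclo[4.2.0]octa-1,3,5-trien-7-one (both C8 epimers)
Conditions: HF (48% aq.), MeCN, 0 °C to rt
Reagents that add atoms: none
Why: Acidic fluoride cleaves the mixed methyl silyl acetal to the ketone and the alkyl silyl ether to the alcohol, whereas aryl silyl ethers resist these acidic conditions, so the phenol should stay capped.

Step 10
Reactants: 14 8-[(7R)-7-hydroxyoctyl]-5-methoxy-3-[(triisopropylsilyl)oxy]bicyclo[4.2.0]octa-1,3,5-trien-7-one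
Product: 16 (R)-lasiodiplodin triisopropylsilyl ether, via ortho-quinoid ketene 15 (not isolated)
Conditions: hν (350 nm), degassed PhMe (0.001 M), Ar, 20 °C
Reagents that add atoms: none
Why: Proposed new method: excitation of the ketone cleaves the C7–C8 bond in a four-electron electrocyclic opening to the ortho-quinoid vinylketene 15, the tethered secondary hydroxyl adds in the ketene plane to the central carbon, and the enol ester rearomatizes by a 1,5-hydrogen shift from O–H to the exocyclic carbon, which becomes the benzylic CH2 on C6. The closest known reactions are the capture of photochemically or thermally opened benzocyclobutenones by solvent alcohols to give ortho-alkylbenzoates and the macrolactonization of thermally generated acylketenes; neither has been shown for closing a large ring from a benzocyclobutenone. The one ring formed is the 12-membered lactone, closed by 12-exo-dig attack of oxygen on the sp carbon with the C=O π bond outside the new ring. No stereocenter is created: C8 becomes CH2, so both epimers of 14 converge, and the carbinol keeps its R configuration because only its O–H bond reacts. The step needs intramolecular capture to win over ketene dimerization and intermolecular esterification, which the high dilution, the silyl cap on the only other hydroxyl and the thermal reclosure of uncaptured ketene to 14 (keeping its steady-state concentration low and recycling material) should secure. Addition to a ketene also avoids acyl substitution at a 2,6-disubstituted benzoyl carbon, and 350 nm light is absorbed by the ketone but not by the product benzoate.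

Step 11
Reactants: 16 (R)-lasiodiplodin triisopropylsilyl ether
Product: 17 (R)-lasiodiplodin
Conditions: TBAF, AcOH, THF, 0 °C
Reagents that add atoms: none
Why: Fluoride-mediated cleavage of the aryl silyl ether (phenoxide is a good leaving group on silicon), with the acetic acid buffer keeping the medium mild for the lactone.

Step 12
Reactants: 17 (R)-lasiodiplodin
Product: 19 5-(hydroxymethyl)lasiodiplodin, via cyclic phenylboronate 18 (not isolated)
Conditions: PhB(OH)2, (CH2O)n, EtCO2H (cat.), PhMe, reflux (Dean–Stark); then propane-1,3-diol, THF, rt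
Reagents that add atoms: formaldehyde (from paraformaldehyde), C=O
Why: Boronate-templated ortho-hydroxymethylation, in which the aryl phenylboronate delivers formaldehyde to an ortho carbon and the cyclic boronate stops the reaction at one CH2O unit; of the two ortho sites, C5 (para to OMe, the position at which resorcylic macrolides undergo electrophilic substitution) should react in preference to C3, which lies between two oxygens.

Step 13
Reactants: 20 (S)-4-methyldihydrofuran-2(3H)-one
Product: 21 (S)-5-hydroxy-4-methylpentan-2-one (in equilibrium with its cyclic hemiketal)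
Conditions: MeLi (1.0 equiv), Et2O, −78 °C; then AcOH
Reagents that add atoms: methyllithium, [Li]C
Why: Mono-addition of methyllithium to the lactone, possible because the tetrahedral lithium alkoxide is stable at −78 °C and collapses to the methyl ketone only on quench; the stereocenter is not involved.

Step 14
Reactants: 21 (S)-5-hydroxy-4-methylpentan-2-one
Product: 22 (S)-3,5-dimethyl-2,3-dihydrofuran
Conditions: H3PO4 (cat.), neat, distillation (bath 140 °C) onto K2CO3
Reagents that add atoms: none
Why: Acid-catalysed dehydration of the cyclic hemiketal gives the more stable endocyclic enol ether, which is removed by distillation as it forms; the stereocenter is not alpha to the oxocarbenium carbon and cannot epimerize.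

Step 15
Reactants: 19 5-(hydroxymethyl)lasiodiplodin; 22 (S)-3,5-dimethyl-2,3-dihydrofuran
Product: 24 lasiodiplactone A, via ortho-quinone methide 23 (not isolated)
Conditions: 22 (5 equiv), PhMe (0.02 M), 150 °C, sealed tube
Reagents that add atoms: none
Why: Thermal loss of water from the ortho-hydroxybenzyl alcohol gives quinone methide 23, which undergoes an inverse-electron-demand hetero-Diels–Alder reaction with the enol ether (oxygen to the methyl-bearing carbon, CH2 to the β-carbon); suprafacial addition fixes the cis ring fusion and approach to the face opposite the allylic methyl should set the ketal carbon and the ring-fusion carbon, both S.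

**Compound list**

1 | 5-iodovanillin (4-hydroxy-3-iodo-5-methoxybenzaldehyde) | COc1cc(C=O)cc(I)c1O | starting material
2 | 2-iodo-6-methoxybenzene-1,4-diol | COc1cc(O)cc(I)c1O | intermediate
3 | 2-iodo-6-methoxy-4-[(triisopropylsilyl)oxy]phenol | COc1cc(O[Si](C(C)C)(C(C)C)C(C)C)cc(I)c1O | intermediate
4 | 2-iodo-6-methoxy-4-[(triisopropylsilyl)oxy]phenyl trifluoromethanesulfonate | COc1cc(O[Si](C(C)C)(C(C)C)C(C)C)cc(I)c1OS(=O)(=O)C(F)(F)F | intermediate
5 | 8-bromooct-1-ene | C=CCCCCCCBr | starting material
6 | (R)-propylene oxide | C[C@@H]1CO1 | starting material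
7 | oct-7-enylmagnesium bromide | C=CCCCCCC[Mg]Br | intermediate
8 | (R)-undec-10-en-2-ol | C=CCCCCCCC[C@@H](C)O | intermediate
9 | (R)-tert-butyldimethyl(undec-10-en-2-yloxy)silane | C=CCCCCCCC[C@@H](C)O[Si](C)(C)C(C)(C)C | intermediate
10 | methyl (9R)-9-[(tert-butyldimethylsilyl)oxy]decanoate | COC(=O)CCCCCCC[C@@H](C)O[Si](C)(C)C(C)(C)C | intermediate
11 | (9R)-1,9-bis[(tert-butyldimethylsilyl)oxy]-1-methoxydec-1-ene (E/Z mixture) | COC(O[Si](C)(C)C(C)(C)C)=CCCCCCC[C@@H](C)O[Si](C)(C)C(C)(C)C | intermediate
12 | 3-methoxy-5-[(triisopropylsilyl)oxy]benzyne | COC1=CC(O[Si](C(C)C)(C(C)C)C(C)C)=CC#C1 | intermediate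
13 | 7-[(tert-butyldimethylsilyl)oxy]-8-{(7R)-7-[(tert-butyldimethylsilyl)oxy]octyl}-5,7-dimethoxy-3-[(triisopropylsilyl)oxy]bicyclo[4.2.0]octa-1,3,5-triene (mixture at C7 and C8) | COc1cc(O[Si](C(C)C)(C(C)C)C(C)C)cc2c1C(OC)(O[Si](C)(C)C(C)(C)C)C2CCCCCC[C@@H](C)O[Si](C)(C)C(C)(C)C | intermediate
14 | 8-[(7R)-7-hydroxyoctyl]-5-methoxy-3-[(triisopropylsilyl)oxy]bicyclo[4.2.0]octa-1,3,5-trien-7-one (both C8 epimers) | COc1cc(O[Si](C(C)C)(C(C)C)C(C)C)cc2c1C(=O)C2CCCCCC[C@@H](C)O | intermediate
15 | {6-[(8R)-8-hydroxynonylidene]-2-methoxy-4-[(triisopropylsilyl)oxy]cyclohexa-2,4-dien-1-ylidene}methanone (ortho-quinoid ketene) | COC1=CC(O[Si](C(C)C)(C(C)C)C(C)C)=CC(=CCCCCCC[C@@H](C)O)C1=C=O | intermediate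
16 | (R)-lasiodiplodin triisopropylsilyl ether, (3R)-14-methoxy-3-methyl-12-[(triisopropylsilyl)oxy]-3,4,5,6,7,8,9,10-octahydro-1H-2-benzoxacyclododecin-1-one | COc1cc(O[Si](C(C)C)(C(C)C)C(C)C)cc2c1C(=O)O[C@H](C)CCCCCCC2 | intermediate
17 | (R)-lasiodiplodin, (3R)-12-hydroxy-14-methoxy-3-methyl-3,4,5,6,7,8,9,10-octahydro-1H-2-benzoxacyclododecin-1-one | COc1cc(O)cc2c1C(=O)O[C@H](C)CCCCCCC2 | intermediate
18 | cyclic phenylboronate of 19 (2-phenyl-4H-1,3,2-benzodioxaborin ring spanning the C4 oxygen and the C5 CH2O; lactone carbinol R) | COc1cc2c(COB(c3ccccc3)O2)c2c1C(=O)O[C@H](C)CCCCCCC2 | intermediate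
19 | 5-(hydroxymethyl)lasiodiplodin, (3R)-12-hydroxy-11-(hydroxymethyl)-14-methoxy-3-methyl-3,4,5,6,7,8,9,10-octahydro-1H-2-benzoxacyclododecin-1-one | COc1cc(O)c(CO)c2c1C(=O)O[C@H](C)CCCCCCC2 | intermediate
20 | (S)-4-methyldihydrofuran-2(3H)-one | O=C1C[C@H](C)CO1 | starting material
21 | (S)-5-hydroxy-4-methylpentan-2-one (open form of (4S)-2,4-dimethyltetrahydrofuran-2-ol) | CC(=O)C[C@H](C)CO | intermediate
22 | (S)-3,5-dimethyl-2,3-dihydrofuran | CC1=C[C@H](C)CO1 | intermediate
23 | (3R)-14-methoxy-3-methyl-11-methylidene-3,4,5,6,7,8,9,10-octahydro-1H-2-benzoxacyclododecine-1,12(11H)-dione (ortho-quinone methide) | COC1=CC(=O)C(=C)C2=C1C(=O)O[C@H](C)CCCCCCC2 | intermediate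
24 | lasiodiplactone A (lactone carbinol R; ketal carbon, ring-fusion CH and CH(CH3) of the furan all S; cis-fused, both furan methyls and the ring-fusion hydrogen on one face) | COc1cc2c(c3c1C(=O)O[C@H](C)CCCCCCC3)C[C@H]1[C@H](C)CO[C@@]1(C)O2 | target

**Step count and risks**

Total: 15 steps. Longest linear sequence: 10 steps (steps 4, 5, 6, 7, 8, 9, 10, 11, 12 and 15, from 5 and 6 to 24).

Steps most likely to fail:

1. Step 10. The ketene may reclose, acylate another molecule, or undergo a hydrogen shift to an ortho-alkenyl benzaldehyde faster than it closes the 12-membered ring. The fallback sets out from 14 and intercepts the same ketene with water, a known capture: irradiation at 350 nm in MeCN/H2O should give the seco acid 2-[(8R)-8-hydroxynonyl]-6-methoxy-4-[(triisopropylsilyl)oxy]benzoic acid F1. This is activated with 2,2'-dipyridyl disulfide and PPh3 as S-(pyridin-2-yl) 2-[(8R)-8-hydroxynonyl]-6-methoxy-4-[(triisopropylsilyl)oxy]benzenecarbothioate F2 and cyclized in refluxing xylene at high dilution (Corey–Nicolaou macrolactonization, carbinol configuration retained). It comes back to the route at 16.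

2. Step 12. Site selectivity between C5 and C3 may be poor, or a second formaldehyde unit may be introduced. The fallback sets out from 17 and separates the choice of site from the carbon–carbon bond formation: bromination with NBS (MeCN, −20 °C) should give 5-bromolasiodiplodin F3, the halogen entering para to OMe and ortho to the hydroxyl as in the halogenation of related resorcylic macrolides, and a monobromide is easily purified. Stille coupling of F3 with (tributylstannyl)methanol (Pd(PPh3)4, dioxane, 100 °C) then installs the CH2OH group and comes back to the route at 19.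

3. Step 15. Facial selectivity may erode, 22 may isomerize to the exocyclic enol ether (which would lead to a spiroketal), or the quinone methide may self-condense. The fallback replaces the cycloaddition by a Friedel–Crafts alkylation and ketalization and sets out from 22 and 17. Vilsmeier–Haack formylation of 22 (POCl3, DMF, 0 °C) should give (4S)-2,4-dimethyl-4,5-dihydrofuran-3-carbaldehyde F4, and reduction (i-Bu2AlH, CH2Cl2, −78 °C) the allylic alcohol [(4S)-2,4-dimethyl-4,5-dihydrofuran-3-yl]methanol F5. With 17, BF3·OEt2 and MgSO4 in Et2O at 0 °C, F5 should ionize, alkylate C5 and close the ketal under equilibrating acid conditions that favour the cis-fused, all-cis arrangement. This bypasses 19 and comes back to the route at 24.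

**Further compounds**

F1 | step 10 | 2-[(8R)-8-hydroxynonyl]-6-methoxy-4-[(triisopropylsilyl)oxy]benzoic acid | COc1cc(O[Si](C(C)C)(C(C)C)C(C)C)cc(CCCCCCC[C@@H](C)O)c1C(=O)O
F2 | step 10 | S-(pyridin-2-yl) 2-[(8R)-8-hydroxynonyl]-6-methoxy-4-[(triisopropylsilyl)oxy]benzenecarbothioate | COc1cc(O[Si](C(C)C)(C(C)C)C(C)C)cc(CCCCCCC[C@@H](C)O)c1C(=O)Sc1ccccn1
F3 | step 12 | 5-bromolasiodiplodin, (3R)-11-bromo-12-hydroxy-14-methoxy-3-methyl-3,4,5,6,7,8,9,10-octahydro-1H-2-benzoxacyclododecin-1-one | COc1cc(O)c(Br)c2c1C(=O)O[C@H](C)CCCCCCC2
F4 | step 15 | (4S)-2,4-dimethyl-4,5-dihydrofuran-3-carbaldehyde | CC1=C(C=O)[C@H](C)CO1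
F5 | step 15 | [(4S)-2,4-dimethyl-4,5-dihydrofuran-3-yl]methanol | CC1=C(CO)[C@H](C)CO1
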